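**Retrosynthetic overview**

1. Carotenoid numbering is used: ring C1–C6 (OH on C3, chain on C6), chain C7–C15 then C15'–C8' (C8' = CHO), methyls C19/C20 on C9/C13 and C20'/C19' on C13'/C9'. The target is (3S,6R)-3-hydroxy-8'-apo-ε-caroten-8'-al, with the hydroxyl cis to the chain.
2. Key disconnection: the C12–C13 σ-bond, formed by a titanium-mediated reductive cross-coupling of two alkynes. The partners are a C16 terminal dienyne (C1–C12, C11≡C12–H) and a C14 propynyl-capped tetraenyne acetal (C13–C8', CH3–C13≡C14). The same operation sets the 11E and 13E alkenes, and its acidic work-up frees the C8' aldehyde.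
3. Enabling feature: C12–C13 is the central bond of the diene C11=C12–C13(C20)=C14. The inner carbons carry only H (C12) and CH3 (C13), and the outer carbons carry the two conjugated arms. Each half therefore maps onto an alkyne, and the size contrast fixes the regiochemistry. The hydroxylated cyclohexene ring (C1–C6) is remote from the reacting carbons.
4. Dienyne: from (R)-α-ionone by C3 allylic oxidation, reduction and Mitsunobu inversion, then ketone-to-alkyne conversion, methylalumination/iodination (9E) and ethynylation. Tetraenyne: 1-propynyllithium plus three stabilised olefinations and acetalization.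
5. Rings: none is formed. The single carbocycle comes intact from α-ionone; the only ring made is the transient titanacyclopentadiene of the key step.

Key step: step 15

Assumption: (R)-α-ionone of high enantiomeric purity (natural grade) is taken as a purchasable material.

**Route**

Step 1
Reactants: 1 (R)-α-ionone
Product: 2 (R)-α-ionone ethylene ketal
Conditions: TMSOCH2CH2OTMS, TMSOTf (cat.), CH2Cl2, −78 °C; then pyridine
Reagents that add atoms: 1,2-bis(trimethylsilyloxy)ethane, C[Si](C)(C)OCCO[Si](C)(C)C
Why: Silyl-triflate-catalysed acetalization (dioxolanation) under aprotic low-temperature conditions masks the side-chain enone without double-bond migration, so C6 and the C7=C8 geometry should stay untouched.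

Step 2
Reactants: 2 (R)-α-ionone ethylene ketal
Product: 3 (6R)-3-oxo-α-ionone ethylene ketal
Conditions: t-BuOOH (70% aq.), NaOCl (aq.), K2CO3, MeCN, 0 °C
Reagents that add atoms: tert-butyl hydroperoxide, CC(C)(C)OO
Why: Radical allylic oxidation by tert-butylperoxyl radicals should attack the only unhindered allylic methylene (C3) and the mixed peroxide collapses to the ring enone, the tertiary C6–H being shielded by the gem-dimethyl group and the side chain.

Step 3
Reactants: 3 (6R)-3-oxo-α-ionone ethylene ketal
Product: 4 (3R,6R)-3-hydroxy-α-ionone ethylene ketal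
Conditions: K[HB(s-Bu)3], THF, −78 °C; then H2O
Reagents that add atoms: none
Why: 1,2-Reduction of the β,β-disubstituted enone by a bulky borohydride, in which hydride should arrive on the face syn to the pseudoaxial C6 chain because the axial C1 methyl blocks the other face, setting C3 as R (hydroxyl trans to the chain).

Step 4
Reactants: 4 (3R,6R)-3-hydroxy-α-ionone ethylene ketal
Product: 5 (3S,6R)-3-(4-nitrobenzoyloxy)-α-ionone ethylene ketal
Conditions: 4-O2NC6H4CO2H, PPh3, DIAD, THF, 0 °C → rt
Reagents that add atoms: 4-nitrobenzoic acid, O=C(O)c1ccc(cc1)[N+](=O)[O-]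
Why: Mitsunobu reaction, in which SN2 displacement of the oxyphosphonium group by the carboxylate inverts C3 to S and so places the oxygen cis to the C6 chain as the target requires.

Step 5
Reactants: 5 (3S,6R)-3-(4-nitrobenzoyloxy)-α-ionone ethylene ketal
Product: 7 (3S,6R)-3-hydroxy-α-ionone, via hydroxy ketal 6 (not isolated)
Conditions: K2CO3 (cat.), MeOH, rt; then PPTS (cat.), acetone–H2O, rt
Reagents that add atoms: water, O
Why: Transesterification (methanolysis) of the activated benzoate followed by mild acid-catalysed acetal hydrolysis, neither of which breaks the C3–O bond or touches C6, so both configurations are retained.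

Step 6
Reactants: 7 (3S,6R)-3-hydroxy-α-ionone
Product: 8 (3S,6R)-3-(tert-butyldimethylsilyloxy)-α-ionone
Conditions: TBSCl, imidazole, DMF, rt
Reagents that add atoms: tert-butyldimethylsilyl chloride, CC(C)(C)[Si](C)(C)Cl
Why: Silyl ether protection of the secondary allylic alcohol carries it through the strongly basic, Lewis acidic and low-valent-metal steps that follow.

Step 7
Reactants: 8 (3S,6R)-3-(tert-butyldimethylsilyloxy)-α-ionone
Product: 10 silyl-protected C13 enyne, via enol phosphate 9 (not isolated)
Conditions: LiN(i-Pr)2 (1.1 equiv), THF, −78 °C; ClP(O)(OEt)2, −78 °C → rt; LiN(i-Pr)2 (2.3 equiv), −78 → 0 °C; aq. NH4Cl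
Reagents that add atoms: none
Why: Ketone-to-alkyne conversion through kinetic enolization at the methyl group, O-phosphorylation and base-induced elimination of the enol phosphate, the low temperature keeping the γ-hydrogen at C6 untouched.

Step 8
Reactants: 10 silyl-protected C13 enyne
Product: 12 silyl-protected (9E)-C14 dienyl iodide, via alkenylalane 11 (not isolated)
Conditions: AlMe3, Cp2ZrCl2 (cat.), ClCH2CH2Cl, rt; then I2, THF, −30 → 0 °C
Reagents that add atoms: trimethylaluminium, C[Al](C)C; iodine, II
Why: Zirconium-catalysed methylalumination (carboalumination) adds CH3 and Al syn across the terminal alkyne with the methyl on the internal carbon (C9), and iodinolysis with retention should give the 9E iodide.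

Step 9
Reactants: 12 silyl-protected (9E)-C14 dienyl iodide
Product: 13 silyl-protected C16 dienyne (C1–C12)
Conditions: HC≡CMgBr, ZnBr2, THF, 0 °C; then 12, Pd(PPh3)4 (cat.), rt
Reagents that add atoms: ethynylmagnesium bromide, C#C[Mg]Br
Why: Negishi coupling of the alkenyl iodide with ethynylzinc bromide proceeds with retention of the 9E geometry and delivers the terminal alkyne C11≡C12–H directly.

Step 10
Reactants: 14 1-propynyllithium; 15 (E)-3-(dimethylamino)prop-2-enal
Product: 17 (E)-hex-2-en-4-ynal, via lithium alkoxide 16 (not isolated)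
Conditions: THF, −78 → 0 °C; then 2 M aq. HCl, 0 °C
Reagents that add atoms: water, O
Why: 1,2-Addition of the acetylide to the vinylogous formamide followed by acid-mediated hydrolysis and loss of dimethylamine (three-carbon enal homologation) should give the conjugated E-enynal as the thermodynamic elimination product.

Step 11
Reactants: 17 (E)-hex-2-en-4-ynal; 18 2-(triphenylphosphoranylidene)propanal
Product: 19 (2E,4E)-2-methylocta-2,4-dien-6-ynal
Conditions: CH2Cl2, rt
Reagents that add atoms: none
Why: Wittig olefination with a stabilised α-methyl ylide gives the E-trisubstituted enal, and the α-branched product is less reactive than 17 so that a single homologation should occur.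

Step 12
Reactants: 19 (2E,4E)-2-methylocta-2,4-dien-6-ynal; 20 diethyl [(E)-2-(cyclohexylamino)ethenyl]phosphonate
Product: 22 (2E,4E,6E)-4-methyldeca-2,4,6-trien-8-ynal, via azatriene 21 (not isolated)
Conditions: NaH, THF, 0 °C → rt; then aq. oxalic acid, rt
Reagents that add atoms: water, O
Why: Horner–Wadsworth–Emmons formyl-olefination with the metalated enamine phosphonate gives the E-configured unsaturated imine, which aqueous oxalic acid hydrolyses to the E-enal.

Step 13
Reactants: 22 (2E,4E,6E)-4-methyldeca-2,4,6-trien-8-ynal; 18 2-(triphenylphosphoranylidene)propanal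
Product: 23 (2E,4E,6E,8E)-2,6-dimethyldodeca-2,4,6,8-tetraen-10-ynal
Conditions: toluene, 70 °C
Reagents that add atoms: none
Why: A second Wittig olefination with the stabilised α-methyl ylide should install the E-trisubstituted C10'=C9' alkene and the terminal aldehyde carbon C8' in one step.

Step 14
Reactants: 23 (2E,4E,6E,8E)-2,6-dimethyldodeca-2,4,6,8-tetraen-10-ynal
Product: 24 (2E,4E,6E,8E)-1,1-dimethoxy-2,6-dimethyldodeca-2,4,6,8-tetraen-10-yne
Conditions: HC(OMe)3, MeOH, PPTS (cat.), rt; then Et3N
Reagents that add atoms: trimethyl orthoformate, COC(OC)OC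
Why: Acid-catalysed acetalization with orthoformate as water scavenger masks the aldehyde against the Grignard reagent and the low-valent titanium of the next step.

Step 15
Reactants: 24 (2E,4E,6E,8E)-1,1-dimethoxy-2,6-dimethyldodeca-2,4,6,8-tetraen-10-yne; 13 silyl-protected C16 dienyne (C1–C12)
Product: 28 (3S,6R)-3-(tert-butyldimethylsilyloxy)-8'-apo-ε-caroten-8'-al, via titanacyclopropene 25 (not isolated), via titanacyclopentadiene 26 (not isolated), via dimethyl acetal 27 (not isolated)
Conditions: 24, Ti(OiPr)4 (1.1 equiv), i-PrMgCl (2.2 equiv), Et2O, −78 → −50 °C; then 13, −50 → −30 °C; then 1 M aq. HCl, THF, 0 °C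
Reagents that add atoms: water, O
Why: Proposed new method: diisopropoxy(η2-propene)titanium, formed from Ti(OiPr)4 and two equivalents of i-PrMgCl, should exchange propene for the triple bond of 24 (the strongest π-acid present) to give titanacyclopropene 25, the terminal alkyne of 13 should then insert into the less hindered Ti–C13 bond with its CH carbon (C12) bonding to C13 to give titanacyclopentadiene 26, and protonolysis of both Ti–C bonds with retention followed by acetal hydrolysis gives 28. The closest known reaction type is the titanium-alkoxide-mediated reductive cross-coupling of an internal alkyne with a terminal alkyne to give (E,E)-1,3-dienes; new here is its use on a conjugated tetraenyne paired with a conjugated dienyne. No ring of the target is closed; the only ring formed is the transient five-membered titanacycle, closed by insertion of the second alkyne into the titanacyclopropene (a formal oxidative cyclisation of two alkynes on divalent titanium). No sp3 stereocentre is created; the 11E and 13E geometries follow from syn addition across each alkyne inside the metallacycle, which holds C10 trans to C13 and C12 trans to C15, and from retentive protonolysis. The step needs cross-coupling over homocoupling and one of four regiochemistries: the first is secured by forming 25 completely before 13 is added at −50 °C, the second by the size contrast at each alkyne (H against dienyl at C12/C11, CH3 against tetraenyl at C13/C14), which places both conjugated arms next to titanium and the small groups at the new bond. The silyl ether and the acetal are inert to these reagents, and the di- and trisubstituted alkenes bind titanium far more weakly than the alkyne.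

Step 16
Reactants: 28 (3S,6R)-3-(tert-butyldimethylsilyloxy)-8'-apo-ε-caroten-8'-al
Product: 29 (3S,6R)-3-hydroxy-8'-apo-ε-caroten-8'-al
Conditions: Bu4NF, AcOH, THF, 0 °C → rt
Reagents that add atoms: none
Why: Fluoride-mediated desilylation buffered with acetic acid liberates the C3 hydroxyl without breaking the C3–O bond or exposing the polyenal to basic fluoride, so configuration and alkene geometry should be retained.

**Compound list**

1 | (R)-α-ionone, (3E)-4-[(1R)-2,6,6-trimethylcyclohex-2-en-1-yl]but-3-en-2-one | CC1=CCCC(C)(C)[C@H]1/C=C/C(C)=O | starting material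
2 | (R)-α-ionone ethylene ketal, 2-methyl-2-{(E)-2-[(1R)-2,6,6-trimethylcyclohex-2-en-1-yl]ethenyl}-1,3-dioxolane | CC1=CCCC(C)(C)[C@H]1/C=C/C2(C)OCCO2 | intermediate
3 | (6R)-3-oxo-α-ionone ethylene ketal, (4R)-3,5,5-trimethyl-4-[(E)-2-(2-methyl-1,3-dioxolan-2-yl)ethenyl]cyclohex-2-en-1-one | CC1=CC(=O)CC(C)(C)[C@H]1/C=C/C2(C)OCCO2 | intermediate
4 | (3R,6R)-3-hydroxy-α-ionone ethylene ketal (hydroxyl trans to chain), (1R,4R)-3,5,5-trimethyl-4-[(E)-2-(2-methyl-1,3-dioxolan-2-yl)ethenyl]cyclohex-2-en-1-ol | CC1=C[C@H](O)CC(C)(C)[C@H]1/C=C/C2(C)OCCO2 | intermediate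
5 | (3S,6R)-3-(4-nitrobenzoyloxy)-α-ionone ethylene ketal, (1S,4R)-3,5,5-trimethyl-4-[(E)-2-(2-methyl-1,3-dioxolan-2-yl)ethenyl]cyclohex-2-en-1-yl 4-nitrobenzoate | CC1=C[C@@H](OC(=O)c2ccc(cc2)[N+](=O)[O-])CC(C)(C)[C@H]1/C=C/C3(C)OCCO3 | intermediate
6 | (3S,6R)-3-hydroxy-α-ionone ethylene ketal (hydroxyl cis to chain) | CC1=C[C@@H](O)CC(C)(C)[C@H]1/C=C/C2(C)OCCO2 | intermediate
7 | (3S,6R)-3-hydroxy-α-ionone, (3E)-4-[(1R,4S)-4-hydroxy-2,6,6-trimethylcyclohex-2-en-1-yl]but-3-en-2-one | CC1=C[C@@H](O)CC(C)(C)[C@H]1/C=C/C(C)=O | intermediate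
8 | (3S,6R)-3-(tert-butyldimethylsilyloxy)-α-ionone | CC1=C[C@@H](O[Si](C)(C)C(C)(C)C)CC(C)(C)[C@H]1/C=C/C(C)=O | intermediate
9 | diethyl (3E)-4-[(1R,4S)-4-(tert-butyldimethylsilyloxy)-2,6,6-trimethylcyclohex-2-en-1-yl]buta-1,3-dien-2-yl phosphate | CC1=C[C@@H](O[Si](C)(C)C(C)(C)C)CC(C)(C)[C@H]1/C=C/C(=C)OP(=O)(OCC)OCC | intermediate
10 | tert-butyl{[(1S,4R)-4-[(1E)-but-1-en-3-yn-1-yl]-3,5,5-trimethylcyclohex-2-en-1-yl]oxy}dimethylsilane | CC1=C[C@@H](O[Si](C)(C)C(C)(C)C)CC(C)(C)[C@H]1/C=C/C#C | intermediate
11 | dimethyl[(1E,3E)-4-[(1R,4S)-4-(tert-butyldimethylsilyloxy)-2,6,6-trimethylcyclohex-2-en-1-yl]-2-methylbuta-1,3-dien-1-yl]alane | CC1=C[C@@H](O[Si](C)(C)C(C)(C)C)CC(C)(C)[C@H]1/C=C/C(C)=C/[Al](C)C | intermediate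
12 | tert-butyl{[(1S,4R)-4-[(1E,3E)-4-iodo-3-methylbuta-1,3-dien-1-yl]-3,5,5-trimethylcyclohex-2-en-1-yl]oxy}dimethylsilane | CC1=C[C@@H](O[Si](C)(C)C(C)(C)C)CC(C)(C)[C@H]1/C=C/C(C)=C/I | intermediate
13 | tert-butyldimethyl{[(1S,4R)-3,5,5-trimethyl-4-[(1E,3E)-3-methylhexa-1,3-dien-5-yn-1-yl]cyclohex-2-en-1-yl]oxy}silane | CC1=C[C@@H](O[Si](C)(C)C(C)(C)C)CC(C)(C)[C@H]1/C=C/C(C)=C/C#C | intermediate
14 | 1-propynyllithium | [Li]C#CC | starting material
15 | (E)-3-(dimethylamino)prop-2-enal | CN(C)/C=C/C=O | starting material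
16 | lithium (E)-1-(dimethylamino)hex-1-en-4-yn-3-olate | CC#CC(O[Li])/C=C/N(C)C | intermediate
17 | (E)-hex-2-en-4-ynal | CC#C/C=C/C=O | intermediate
18 | 2-(triphenylphosphoranylidene)propanal | CC(C=O)=P(c1ccccc1)(c1ccccc1)c1ccccc1 | starting material
19 | (2E,4E)-2-methylocta-2,4-dien-6-ynal | CC#C/C=C/C=C(\C)C=O | intermediate
20 | diethyl [(E)-2-(cyclohexylamino)ethenyl]phosphonate | CCOP(=O)(OCC)/C=C/NC1CCCCC1 | starting material
21 | N-cyclohexyl-(2E,4E,6E)-4-methyldeca-2,4,6-trien-8-yn-1-imine | CC#C/C=C/C=C(C)/C=C/C=NC1CCCCC1 | intermediate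
22 | (2E,4E,6E)-4-methyldeca-2,4,6-trien-8-ynal | CC#C/C=C/C=C(C)/C=C/C=O | intermediate
23 | (2E,4E,6E,8E)-2,6-dimethyldodeca-2,4,6,8-tetraen-10-ynal | CC#C/C=C/C=C(C)/C=C/C=C(\C)C=O | intermediate
24 | (2E,4E,6E,8E)-1,1-dimethoxy-2,6-dimethyldodeca-2,4,6,8-tetraen-10-yne | CC#C/C=C/C=C(C)/C=C/C=C(\C)C(OC)OC | intermediate
25 | diisopropoxytitanacyclopropene of 24 (Ti bridging C13 and C14; CH3 on C13, tetraenyl acetal arm on C14) | CC1=C(/C=C/C=C(C)/C=C/C=C(\C)C(OC)OC)[Ti]1(OC(C)C)OC(C)C | intermediate
26 | 1,1-diisopropoxy-1-titanacyclopenta-2,4-diene (Ti–C11(silyloxy-ring dienyl arm)=C12H–C13(CH3)=C14(tetraenyl acetal arm)–Ti) | CC1=C[C@@H](O[Si](C)(C)C(C)(C)C)CC(C)(C)[C@H]1/C=C/C(C)=C/C2=CC(C)=C(/C=C/C=C(C)/C=C/C=C(\C)C(OC)OC)[Ti]2(OC(C)C)OC(C)C | intermediate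
27 | (3S,6R)-3-(tert-butyldimethylsilyloxy)-8'-apo-ε-caroten-8'-al dimethyl acetal (all-E) | CC1=C[C@@H](O[Si](C)(C)C(C)(C)C)CC(C)(C)[C@H]1/C=C/C(C)=C/C=C/C(C)=C/C=C/C=C(C)/C=C/C=C(\C)C(OC)OC | intermediate
28 | (3S,6R)-3-(tert-butyldimethylsilyloxy)-8'-apo-ε-caroten-8'-al (all-E) | CC1=C[C@@H](O[Si](C)(C)C(C)(C)C)CC(C)(C)[C@H]1/C=C/C(C)=C/C=C/C(C)=C/C=C/C=C(C)/C=C/C=C(\C)C=O | intermediate
29 | (3S,6R)-3-hydroxy-8'-apo-ε-caroten-8'-al, (2E,4E,6E,8E,10E,12E,14E,16E)-17-[(1R,4S)-4-hydroxy-2,6,6-trimethylcyclohex-2-en-1-yl]-2,6,11,15-tetramethylheptadeca-2,4,6,8,10,12,14,16-octaenal | CC1=C[C@@H](O)CC(C)(C)[C@H]1/C=C/C(C)=C/C=C/C(C)=C/C=C/C=C(C)/C=C/C=C(\C)C=O | target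

**Totals**

Total step count: 16. Longest linear sequence: 11 steps (steps 1–9, 15, 16).

**Steps most likely to fail**

1. Step 15 (Proposed new method). What may go wrong: the low-valent titanium may bind the conjugated polyene of 24 or drift into an allenyl-type titanium species through the neighbouring C15=C15' bond. The terminal alkyne of 13 may insert the wrong way round or merely protonate the titanacyclopropene, and homocoupling may compete. The fallback uses known hydrozirconation and Negishi coupling; it sets out from 24 and 13 and comes back at 27, hence 28. Alkyne 24 is treated with excess Cp2Zr(H)Cl (THF, rt), which should equilibrate zirconium onto the methyl-bearing carbon C13 and give the (E)-alkenylzirconocene chloride F1. Iodination in the same flask (I2, 0 °C) gives the (E)-alkenyl iodide F2. Dienyne 13 is hydrozirconated (Cp2Zr(H)Cl, THF, rt) to the (E)-trienylzirconocene chloride F3. F3 is coupled with F2 under Pd(PPh3)4 and ZnCl2 (THF, rt) with retention at both alkenyl carbons to give acetal 27, and the dilute-acid work-up of step 15 then delivers 28.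

2. Step 4. What may go wrong: the allylic oxyphosphonium intermediate may ionise (loss of clean inversion, allylic transposition) or eliminate to the ring diene. The same fallback also corrects any shortfall in facial selectivity in step 3. It sets out from 4 and comes back at 7. Hydroxy ketal 4 is stirred with dilute aqueous HCl in THF at rt, which removes the dioxolane and epimerises C3 through the ring allyl cation, the known acid-mediated equilibration of 3-hydroxy-ε end groups. This gives (3S,6R)-3-hydroxy-α-ionone 7 together with its epimer (3R,6R)-3-hydroxy-α-ionone F4. Chromatography should separate the two; F4 is resubmitted to the equilibration and 7 enters step 6.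

3. Step 8. What may go wrong: the Lewis acidic AlMe3/zirconocene system may ionise the allylic silyl ether, or carbometalation may be incomplete on the conjugated enyne. The fallback sets out from 8 and comes back at 13, bypassing steps 7–9. Ketone 8 undergoes Horner–Wadsworth–Emmons olefination with the lithium anion of diethyl [3-(trimethylsilyl)prop-2-yn-1-yl]phosphonate (n-BuLi, THF, −78 °C → rt) to give the trimethylsilyl-capped dienyne F5. Its 9E isomer is separated from the minor 9Z isomer by chromatography. K2CO3 in MeOH then removes the alkynyl silane to give 13.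

**Further compounds**

F1 | step 15 | chloro[(2E,4E,6E,8E,10E)-12,12-dimethoxy-7,11-dimethyldodeca-2,4,6,8,10-pentaen-2-yl]bis(cyclopentadienyl)zirconium | Cl[Zr](C1C=CC=C1)(C1C=CC=C1)/C(C)=C/C=C/C=C(C)/C=C/C=C(\C)C(OC)OC
F2 | step 15 | (2E,4E,6E,8E,10E)-11-iodo-1,1-dimethoxy-2,6-dimethyldodeca-2,4,6,8,10-pentaene | I/C(C)=C/C=C/C=C(C)/C=C/C=C(\C)C(OC)OC
F3 | step 15 | chloro[(1E,3E,5E)-6-[(1R,4S)-4-(tert-butyldimethylsilyloxy)-2,6,6-trimethylcyclohex-2-en-1-yl]-4-methylhexa-1,3,5-trien-1-yl]bis(cyclopentadienyl)zirconium | CC1=C[C@@H](O[Si](C)(C)C(C)(C)C)CC(C)(C)[C@H]1/C=C/C(C)=C/C=C/[Zr](Cl)(C2C=CC=C2)C2C=CC=C2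
F4 | step 4 | (3R,6R)-3-hydroxy-α-ionone, (3E)-4-[(1R,4R)-4-hydroxy-2,6,6-trimethylcyclohex-2-en-1-yl]but-3-en-2-one | CC1=C[C@H](O)CC(C)(C)[C@H]1/C=C/C(C)=O
F5 | step 8 | tert-butyldimethyl{[(1S,4R)-3,5,5-trimethyl-4-[(1E,3E)-3-methyl-6-(trimethylsilyl)hexa-1,3-dien-5-yn-1-yl]cyclohex-2-en-1-yl]oxy}silane | CC1=C[C@@H](O[Si](C)(C)C(C)(C)C)CC(C)(C)[C@H]1/C=C/C(C)=C/C#C[Si](C)(C)C
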